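**Assumptions:** The target SMILES corresponds to (R) at both carbinol carbons; I checked this by CIP analysis. (R)-1,2-Epoxypentane is taken as available, either commercial or from racemic epoxide by Jacobsen hydrolytic kinetic resolution. The Vilsmeier formylation in Step 3 is assumed to go at C2 of the aryl bromide, ortho to Br and OBn and para to the other OBn.

## Retrosynthetic overview
1. Integracin B is a 2,4-dihydroxy-6-(8-hydroxyundecyl)benzoate ester of (R)-1-(3,5-dihydroxyphenyl)undecan-8-ol. Disconnect the final four O-benzyl groups first (one global hydrogenolysis).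
2. Disconnect the benzoate ring's C(sp2)–C(sp3) bond (B-alkyl Suzuki) to give an aryl bromo-ester and an alkyl-9-BBN derived from one alkenol.
3. Disconnect the ester C–O bond to give 2-bromo-4,6-bis(benzyloxy)benzoic acid and the aryl-chain alcohol. That alcohol comes from the same alkenol by Suzuki coupling with a commercial aryl bromide.
4. The alkenol is (R)-1,2-epoxypentane plus a hexenyl Grignard. This sets the only stereocentre type, used twice. No ring is formed; both benzene rings come from commercial 1-bromo-3,5-bis(benzyloxy)benzene. The acid carbon is added by Vilsmeier formylation then Pinnick oxidation.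

## Route

**Step 1**
Reactants: 1 (R)-1,2-epoxypentane; 2 6-bromohex-1-ene
Product: 3 (R)-undec-10-en-4-ol
Conditions: Mg, THF (2 → hex-5-enylMgBr); then 1, CuI (10 mol%), THF, –20 → 0 °C
Reagents that add atoms: none (the hexenyl group comes from 2)
Why: Cu-catalysed Grignard opening of the terminal epoxide occurs at the unhindered CH2. The stereocentre is not touched, so (R) epoxide gives (R) alcohol (same priority order O > chain > propyl).

**Step 2**
Reactants: 3 (R)-undec-10-en-4-ol; 4 1-bromo-3,5-bis(benzyloxy)benzene
Product: 5 (R)-11-[3,5-bis(benzyloxy)phenyl]undecan-4-ol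
Conditions: 9-BBN-H (2.2 equiv), THF, rt; then 4, Pd(dppf)Cl2 (5 mol%), aq. K3PO4, THF, 60 °C
Reagents that add atoms: none (9-BBN boron is lost; net result is anti-Markovnikov hydroarylation)
Why: Hydroboration of the terminal alkene (the first equivalent of 9-BBN caps the OH as O–B) followed by B-alkyl Suzuki coupling gives the Ar–(CH2)7 chain. The carbinol is untouched and retains (R).

**Step 3**
Reactants: 4 1-bromo-3,5-bis(benzyloxy)benzene
Product: 6 2-bromo-4,6-bis(benzyloxy)benzaldehyde
Conditions: POCl3, DMF, 0 → 60 °C
Reagents that add atoms: DMF, CN(C)C=O (supplies the CHO)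
Why: Vilsmeier–Haack formylation occurs at the position ortho to one OBn and para to the other, which is ortho to Br. This places the future carboxyl next to an OBn and the future alkyl-bearing carbon, giving the 2,4-dioxygenated-6-substituted pattern.

**Step 4**
Reactants: 6 aldehyde
Product: 7 2-bromo-4,6-bis(benzyloxy)benzoic acid
Conditions: NaClO2, NaH2PO4, 2-methyl-2-butene, t-BuOH/H2O, rt
Reagents that add atoms: sodium chlorite, [Na+].[O-]Cl=O (supplies the O)
Why: Pinnick oxidation is chemoselective for the aldehyde. The alkene scavenges HOCl, which prevents chlorination of the electron-rich ring.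

**Step 5**
Reactants: 7 acid; 5 alcohol
Product: 8 ester, i.e. (R)-11-[3,5-bis(benzyloxy)phenyl]undecan-4-yl 2-bromo-4,6-bis(benzyloxy)benzoate
Conditions: (COCl)2, cat. DMF, CH2Cl2, 0 °C → rt; then 5, DMAP, Et3N, CH2Cl2, 0 → 40 °C
Reagents that add atoms: none (oxalyl chloride only activates the acid; its atoms are lost)
Why: Acid-chloride acylation of a secondary alcohol with DMAP catalysis overcomes the 2,6-disubstituted hindrance. The C–O bond of the carbinol is not broken, so (R) is retained. Yamaguchi is avoided because the electron-rich aroyl carbonyl would be less electrophilic than the trichlorobenzoyl one.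

**Step 6**
Reactants: 8 bromo-ester; 3 alkenol
Product: 9 fully protected integracin B
Conditions: 3 + 9-BBN-H (2.2 equiv), THF, rt; then 8, Pd(dppf)Cl2 (5 mol%), aq. K3PO4, THF/DMF, 60 °C
Reagents that add atoms: none
Why: B-alkyl Suzuki coupling with the aryl bromide, which has only one ortho substituent, installs the (R)-8-hydroxyundecyl chain on the acid ring. The hindered aryl ester and the benzyl ethers survive, and the carbinol is untouched.

**Step 7**
Reactants: 9 protected target
Product: 10 integracin B
Conditions: H2 (1 atm), 10% Pd/C, EtOAc/MeOH, rt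
Reagents that add atoms: none (H2 adds only hydrogen)
Why: Hydrogenolysis removes all four aryl benzyl ethers. The salicylate ester, the secondary alcohol and both stereocentres are inert, and no alkene remains.

## Compound list
1 | (R)-1,2-epoxypentane | CCC[C@@H]1CO1 | starting material
2 | 6-bromohex-1-ene | C=CCCCCBr | starting material
3 | (R)-undec-10-en-4-ol | CCC[C@@H](O)CCCCCC=C | intermediate
4 | 1-bromo-3,5-bis(benzyloxy)benzene | Brc1cc(OCc2ccccc2)cc(OCc2ccccc2)c1 | starting material
5 | (R)-11-[3,5-bis(benzyloxy)phenyl]undecan-4-ol | CCC[C@@H](O)CCCCCCCc1cc(OCc2ccccc2)cc(OCc2ccccc2)c1 | intermediate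
6 | 2-bromo-4,6-bis(benzyloxy)benzaldehyde | O=Cc1c(Br)cc(OCc2ccccc2)cc1OCc1ccccc1 | intermediate
7 | 2-bromo-4,6-bis(benzyloxy)benzoic acid | OC(=O)c1c(Br)cc(OCc2ccccc2)cc1OCc1ccccc1 | intermediate
8 | bromo-ester of 5 and 7 | O=C(O[C@H](CCC)CCCCCCCc1cc(OCc2ccccc2)cc(OCc2ccccc2)c1)c1c(Br)cc(OCc2ccccc2)cc1OCc1ccccc1 | intermediate
9 | tetra-O-benzyl integracin B | CCC[C@@H](O)CCCCCCCc1cc(OCc2ccccc2)cc(OCc2ccccc2)c1C(=O)O[C@H](CCC)CCCCCCCc1cc(OCc2ccccc2)cc(OCc2ccccc2)c1 | intermediate
10 | integracin B | CCC[C@@H](O)CCCCCCCc1cc(O)cc(O)c1C(=O)O[C@H](CCC)CCCCCCCc1cc(O)cc(O)c1 | target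

**Total steps:** 7.
**Longest linear sequence:** 5 steps, either 1→2→5→6→7 from the epoxide or 3→4→5→6→7 from the aryl bromide.

**Three steps most likely to fail**
1. **Step 5 (hindered, electron-rich 2,6-disubstituted benzoic acid with a secondary alcohol).**
   Fallback: make the (S)-enantiomer of 5 from (S)-epoxypentane and esterify under Mitsunobu conditions (DIAD, PPh3). The inversion delivers the (R) ester.
2. **Step 3 (Vilsmeier regioselectivity and benzyl ether stability).**
   Fallback: start from commercial 2,4,6-trihydroxybenzaldehyde. Dibenzylate it, convert the remaining 2-OH to the triflate, oxidise to the acid, then use the aryl triflate instead of the bromide in the Step 5/6 sequence.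
3. **Step 6 (B-alkyl Suzuki with a free-OH alkylborane on the hindered ester).**
   Fallback: replace it with a Heck coupling of alkenol 3 and bromide 8. Any styrenyl or chain-walked alkene isomers are saturated in the final hydrogenation, which also removes the benzyl groups.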